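## Structural features

The target is an elemanolide, numbered here on the elemane skeleton: vinyl C1=C2, propenyl arm C4(=C3)–C15, ring C5–C10, lactone carbons C11–C13, methyl C14. A cyclohexane (C5–C10) carries a trans-fused α-methylene-γ-butyrolactone across C6–C7, with the lactone oxygen on C6 and C11(=C13)–C12 on C7. C10 is quaternary (methyl and vinyl) and adjoins C5, which bears the 3-hydroxyprop-1-en-2-yl arm. C5, C6, C7 and C8 are four contiguous stereocentres whose substituents alternate between the two faces, so all four are equatorial while the C10 methyl is axial. C8 carries an ester of (R)-3-hydroxy-2-methylpropanoic acid, a sixth stereocentre outside the ring. Fragile elements are the exo-methylene lactone (a Michael acceptor), the possible translactonisation from O6 to O8 whenever O8 is free, the epimerisable α-centre and β-hydroxyl of the side chain, and three terminal alkenes that exclude ozonolysis, hydrogenation and late dihydroxylation. The real difficulty is the unbroken array C10–C5–C6–C7–C8 (one quaternary, four tertiary centres) together with telling O6, O8, O15 and the side-chain oxygen apart. The key step uses the adjacency of C6 and C7 in the carbocycle: a C6 aldehyde and an allyl metal spanning C13–C11–C7 are joined at C6–C7, which closes ring C5–C10, sets C6 and C7, and leaves the hydroxyl and the acrylate where the lactone needs them.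

## Logic of the disconnections

33 is traced to 32 by cutting only the two O–Si bonds at O15 and at the side-chain oxygen. Both primary alcohols stay masked to the end, so the last step removes silicon and nothing else. The forward step needs a fluoride source that is neither basic nor nucleophilic toward the enoate, the ester and its α-centre.

32 is cut at the C8 O–acyl bond into 27 and 30. This is convergent and takes the remote stereocentre from the chiral pool (30 from 28 through 29). The forward acylation must esterify a hindered secondary alcohol beside a lactone without translactonisation toward O8 and without epimerising the acid.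

27 goes back to 26 (O8–Si) and 26 to 25 (lactone bond C12–O6). O8 is kept silylated while the ring closes, so O6 is the only oxygen that can attack the ester. The forward steps need an acid closure that spares the C8 ether, then removal of that ether in the presence of the more robust one at O15.

25 is cut at the ring bond C6–C7 to the acyclic 23 (through 24). C6 becomes an aldehyde and C7 the γ-terminus of a 2-(alkoxycarbonyl)allyl metal generated from the C13 bromide. One step then gives the carbocycle, two stereocentres and the acrylate, and the precursor holds only C5, C8 and C10. The forward step must close anti (C6–O α, C7–C11 β). The design therefore relies on an allylchromium that equilibrates to its (E)-form, so the readily made (Z)-bromide suffices. The aldehyde, whose C5 centre is allylic and α to the carbonyl, is unveiled last, and O15 carries a silyl group that survives every acidic step.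

23 comes from 22 (oxidation level of C6), 22 from 21 (O6 ether), 21 from 20 (C13–Br with allylic transposition), and 20 from 18 and 19 (bond C7–C11). The acrylate unit is thus added to a C7 aldehyde, and the carbinol centre created there is erased by the transposition, so it needs no control. The demands are that O6 stays masked while C7 is an aldehyde, and that its unmasking tolerates an allylic bromide, an enoate and silyl ethers.

18 is traced through 17 and 16 to 15, and 15 to 14. The C7 aldehyde comes from the terminal 1,2-diol, which is revealed from its acetonide, silylated twice and oxidised selectively at the primary position. This leaves the C8 ether in the form needed later. The acetonide cleavage must spare the O15 and O6 ethers.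

14 goes back to 13 (C1=C2 by carbonyl olefination) and 13 to 12 (reduction at C1). The lactone in 12 ties C1 to O6. Opening it through the lactol turns one end into the vinyl group and frees the other as the only hydroxyl. The olefination must work on a hindered, α-quaternary lactol.

12 is cut at C10–C14 to 10, and 10 at C10–C9 to 6 and 8 (8 from 7). Both bonds are made by enolate alkylation on the face opposite the C5 substituent. The C9 chain must therefore enter first and the methyl last to give the C10/C5 relation of the target. 8 brings C7–C9 with C8 already set. The first alkylation needs a β-alkoxy electrophile reactive enough for a lactone enolate.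

6 is cut at C4–C5 into 4 and 5 (4 from 2, 2 from 1). Conjugate addition to the butenolide sets the first stereocentre, from which C10, then C6 and C7, are relayed. The forward step needs catalyst control of the enantioface with an α-branched alkenyl nucleophile that already carries O15.

## Other disconnections considered

Alternative 1: The cut is the ring bond C9–C10, with a transient C1–C2 bond. Irradiation of the enolised keto aldehyde A1 adds the enol double bond across the tethered isopropenyl group, and retro-aldol fragmentation in the same flask leads to the cyclohexanone A2 (de Mayo reaction).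
- In favour: the quaternary centre C10 and the carbocycle arise in one reagent-free step from a chain with a single stereocentre, and the two carbons of the future vinyl group arrive with C10.
- Against: A2 has no oxygen at C6, no carbon at C7, a ketone at C8 and both arms at the wrong oxidation pattern. The four-atom tether makes the straight versus crossed regiochemistry of the photocycloaddition uncertain. A2 is a 1,5-dicarbonyl compound open to intramolecular aldol reactions.
- Structure: the alternative is the better plan for C10 (one step instead of two alkylations). The chosen plan is better for the C6–C7–C8 triad, which the alternative must build on the ring afterwards, one centre at a time.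
- Mechanism: an excited-state cycloaddition is harder to predict than the chelated ground-state chair of the chromium step.
- Step economy: the alternative is equal or better up to the ring closure, but needs roughly ten further steps after it against four here.

Alternative 2: The cut is C12–O6 and C11–C12, with C12 supplied by CO. The trans-2-ethynylcyclohexanol A3 is treated with PdI2 and PBu3 under CO: alkoxycarbonylation at O6, syn addition across the ethynyl group and protonolysis give the lactone A4.
- In favour: the Michael acceptor appears at the very end from a robust alkyne, no acrylate ester has to be carried or transesterified, and the lactone regiochemistry is unambiguous. On these points, and on atom economy, the alternative is the better plan.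
- Equal: A4 is the tert-butyldimethylsilyl counterpart of 26, so the endgame would be as short as the chosen one.
- Against: the key step forms neither the carbocycle nor any stereocentre. A3 must already contain all four contiguous ring centres, including a trans-diequatorial hydroxyl/ethynyl pair, so the central problem is moved upstream and left unsolved. A trans-fused closure is more strained than a cis one, CO under pressure is needed, and palladium hydride species could isomerise the terminal alkenes.
- Overall: the chosen plan is better in structural terms because ring, C6, C7 and acrylate come from one step.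

Alternative 3: The cut is C5–C6. MeAlCl2 activates the C6 aldehyde of the allylsilane A5, C5 attacks, and loss of silicon creates the C4=C3 methylene of A6 (Prins–Sakurai closure).
- In favour: the allylsilane is stable through many steps, and ring, C5, C6 and the exocyclic methylene with O15 in place are formed together. No stoichiometric chromium is needed; on reagent handling and waste the alternative is the better plan.
- Equal: both plans close the same ring by adding an allyl metal(loid) to an aldehyde with two new stereocentres.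
- Against: the attacking carbon C5 sits next to the quaternary C10. The aldehyde in A5 has an acidic α-hydrogen at C7 and a β-silyloxy group at C8, so Lewis acid can cause epimerisation or β-elimination. The open transition state gives less control of the C5/C6 relation than the closed chromium chair. The C7 arm in A6 is a saturated acetate, so the α-methylene group must be added after lactonisation under basic conditions. A5 requires C7, C8 and the remote quaternary C10 to be set on an open chain, whereas the chosen route sets C10 next to C5 under ring control and leaves C7 to the cyclisation.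
- Step economy: this favours the chosen plan by the late methylenation steps.

Key step: step 17

Notation: TBDPS = tert-butyldiphenylsilyl, TES = triethylsilyl, TBS = tert-butyldimethylsilyl, PMB = 4-methoxybenzyl.

Assumption: the sense of induction of the rhodium–BINAP addition to 5 is taken to follow that established for cyclic enones and unsaturated lactones, so that (R)-BINAP leads to (R)-6; should the sense be the reverse, (S)-BINAP is used with no other change.

## Steps

Step 1
Reactants: 1 bromoallyl alcohol (2-bromoprop-2-en-1-ol)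
Product: 2 [(2-bromoprop-2-en-1-yl)oxy](tert-butyl)diphenylsilane
Conditions: t-BuPh2SiCl, imidazole, CH2Cl2, 0 °C → rt
Reagents that add atoms: tert-butyl(chloro)diphenylsilane, CC(C)(C)[Si](Cl)(c1ccccc1)c1ccccc1
Why: Silyl ether formation at a primary alcohol; the bulky TBDPS group is chosen because it must outlast the acidic acetonide cleavage and lactonisation and must not migrate to the neighbouring alkenyllithium.

Step 2
Reactants: 2 [(2-bromoprop-2-en-1-yl)oxy](tert-butyl)diphenylsilane
Product: 4 pinacol [3-(TBDPS-oxy)prop-1-en-2-yl]boronate, via alkenyllithium 3 (not isolated)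
Conditions: t-BuLi (2.1 equiv), Et2O, −78 °C; then 2-isopropoxy-4,4,5,5-tetramethyl-1,3,2-dioxaborolane, −78 °C → rt
Reagents that add atoms: 2-isopropoxy-4,4,5,5-tetramethyl-1,3,2-dioxaborolane, CC(C)OB1OC(C)(C)C(C)(C)O1
Why: Bromine–lithium exchange on an alkenyl bromide followed by borylation of the alkenyllithium with an alkoxyboronate; at −78 °C the bulky silyl ether is neither transferred to carbon nor expelled.

Step 3
Reactants: 4 pinacol [3-(TBDPS-oxy)prop-1-en-2-yl]boronate; 5 furan-2(5H)-one
Product: 6 (4R)-4-[3-(TBDPS-oxy)prop-1-en-2-yl]oxolan-2-one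
Conditions: [Rh(OH)(cod)]2 (2.5 mol %), (R)-BINAP (6 mol %), dioxane/H2O (10:1), 50 °C
Reagents that add atoms: none
Why: Rhodium-catalysed asymmetric 1,4-addition of an alkenylboron reagent to an unsaturated lactone (Hayashi–Miyaura reaction): transmetalation to [Rh(OH)((R)-BINAP)] (monovalent rhodium), enantioface-selective insertion of 5 and protonolysis by water. The ligand sets C5, and (R)-BINAP is expected to give the (R)-lactone.

Step 4
Reactants: 7 (S)-solketal, [(4S)-2,2-dimethyl-1,3-dioxolan-4-yl]methanol
Product: 8 [(4R)-2,2-dimethyl-1,3-dioxolan-4-yl]methyl trifluoromethanesulfonate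
Conditions: Tf2O, 2,6-lutidine, CH2Cl2, −78 °C; used at once
Reagents that add atoms: trifluoromethanesulfonic anhydride, O=S(=O)(OS(=O)(=O)C(F)(F)F)C(F)(F)F
Why: Sulfonylation of a primary alcohol; the stereocentre is untouched (the descriptor changes only through the priority rules). The triflate is needed because β-alkoxy halides are too sluggish toward lactone enolates.

Step 5
Reactants: 6 (4R)-4-[3-(TBDPS-oxy)prop-1-en-2-yl]oxolan-2-one; 8 [(4R)-2,2-dimethyl-1,3-dioxolan-4-yl]methyl trifluoromethanesulfonate
Product: 10 (3S,4R)-3-{[(4S)-2,2-dimethyl-1,3-dioxolan-4-yl]methyl}-4-[3-(TBDPS-oxy)prop-1-en-2-yl]oxolan-2-one, via lithium enolate 9 (not isolated)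
Conditions: LiN(SiMe3)2, THF, −78 °C; then 8, −78 → −40 °C
Reagents that add atoms: none
Why: Alkylation of a lactone lithium enolate with a primary triflate; the electrophile enters on the face opposite the C5 alkenyl group and gives the 3,4-trans lactone. The silazide base is used so that its conjugate acid does not consume the triflate.

Step 6
Reactants: 10 (3S,4R)-3-{[(4S)-2,2-dimethyl-1,3-dioxolan-4-yl]methyl}-4-[3-(TBDPS-oxy)prop-1-en-2-yl]oxolan-2-one
Product: 12 (3R,4S)-3-{[(4S)-2,2-dimethyl-1,3-dioxolan-4-yl]methyl}-3-methyl-4-[3-(TBDPS-oxy)prop-1-en-2-yl]oxolan-2-one, via lithium enolate 11 (not isolated)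
Conditions: LiN(iPr)2, THF, −78 °C; then MeI, −78 → −30 °C
Reagents that add atoms: iodomethane, CI
Why: Second enolate alkylation, creating the quaternary centre C10; the planar enolate is again attacked opposite the C5 substituent. The methyl group therefore ends trans to it and the C9 chain cis, which is the C10/C5 relation of the target.

Step 7
Reactants: 12 (3R,4S)-3-{[(4S)-2,2-dimethyl-1,3-dioxolan-4-yl]methyl}-3-methyl-4-[3-(TBDPS-oxy)prop-1-en-2-yl]oxolan-2-one
Product: 13 (3R,4S)-lactol of 12 (oxolan-2-ol; anomer mixture)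
Conditions: iBu2AlH, CH2Cl2, −78 °C
Reagents that add atoms: none
Why: Partial reduction of a lactone to the lactol by an aluminium hydride; the tetrahedral aluminate of the hindered α-quaternary lactone persists at −78 °C, which prevents over-reduction.

Step 8
Reactants: 13 (3R,4S)-lactol of 12 (oxolan-2-ol; anomer mixture)
Product: 14 (2R,3S)-3-{[(4S)-2,2-dimethyl-1,3-dioxolan-4-yl]methyl}-3-methyl-2-[3-(TBDPS-oxy)prop-1-en-2-yl]pent-4-en-1-ol
Conditions: Ph3PCH3Br, KOtBu, THF, 0 → 50 °C
Reagents that add atoms: methyltriphenylphosphonium bromide, C[P+](c1ccccc1)(c1ccccc1)c1ccccc1.[Br-]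
Why: Wittig methylenation of the lactol through its open hydroxy-aldehyde form; C1 becomes the vinyl group on the quaternary carbon (no α-hydrogen, hence no epimerisation) and O6 is released as the only free hydroxyl.

Step 9
Reactants: 14 (2R,3S)-3-{[(4S)-2,2-dimethyl-1,3-dioxolan-4-yl]methyl}-3-methyl-2-[3-(TBDPS-oxy)prop-1-en-2-yl]pent-4-en-1-ol
Product: 15 PMB ether of 14
Conditions: NaH, 4-MeOC6H4CH2Cl, tetrabutylammonium iodide (cat.), THF/DMF, 0 °C → rt
Reagents that add atoms: 4-methoxybenzyl chloride, COc1ccc(CCl)cc1
Why: Williamson ether synthesis; the PMB ether masks O6 through the acidic, silylating, oxidising and amine-catalysed steps. It can later be removed oxidatively without touching silyl ethers, the enoate or the allylic bromide.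

Step 10
Reactants: 15 PMB ether of 14
Product: 16 (2S,4S,5R)-4-ethenyl-4-methyl-6-(PMB-oxy)-5-[3-(TBDPS-oxy)prop-1-en-2-yl]hexane-1,2-diol
Conditions: PPTS (cat.), MeOH, 45 °C
Reagents that add atoms: none
Why: Acid-catalysed transacetalisation of a terminal acetonide with methanol; the primary TBDPS ether and the PMB ether are stable to these conditions.

Step 11
Reactants: 16 (2S,4S,5R)-4-ethenyl-4-methyl-6-(PMB-oxy)-5-[3-(TBDPS-oxy)prop-1-en-2-yl]hexane-1,2-diol
Product: 17 1,2-bis(TES) ether of 16
Conditions: Et3SiCl, imidazole, DMAP (cat.), CH2Cl2, 0 °C → rt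
Reagents that add atoms: chlorotriethylsilane, CC[Si](Cl)(CC)CC
Why: Exhaustive silylation of the 1,2-diol; TES is chosen because its primary ether is oxidised directly in the next step, while its secondary ether is kept and is later the most labile silyl group in the molecule.

Step 12
Reactants: 17 1,2-bis(TES) ether of 16
Product: 18 (2S,4S,5R)-4-ethenyl-4-methyl-6-(PMB-oxy)-5-[3-(TBDPS-oxy)prop-1-en-2-yl]-2-(TES-oxy)hexanal
Conditions: (COCl)2, DMSO, CH2Cl2, −78 → −40 °C; then iPr2NEt, −78 → 0 °C
Reagents that add atoms: none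
Why: Swern oxidation in which the primary TES ether is cleaved by the chlorosulfonium salt and oxidised in the same flask, while the secondary TES, TBDPS and PMB ethers persist. Low temperature and a hindered amine protect the α-silyloxy aldehyde from epimerisation at C8.

Step 13
Reactants: 18 (2S,4S,5R)-4-ethenyl-4-methyl-6-(PMB-oxy)-5-[3-(TBDPS-oxy)prop-1-en-2-yl]-2-(TES-oxy)hexanal; 19 methyl acrylate
Product: 20 methyl (4S,6S,7R)-6-ethenyl-3-hydroxy-6-methyl-2-methylidene-8-(PMB-oxy)-7-[3-(TBDPS-oxy)prop-1-en-2-yl]-4-(TES-oxy)octanoate (both C3 epimers)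
Conditions: DABCO (1 equiv), methyl acrylate (excess), MeOH, rt
Reagents that add atoms: none
Why: Baylis–Hillman reaction (amine-catalysed coupling of the acrylate α-carbon with an aldehyde), for which α-oxygenated aldehydes are among the fastest substrates. The new carbinol centre at C7 needs no control because it is erased in the next step.

Step 14
Reactants: 20 methyl (4S,6S,7R)-6-ethenyl-3-hydroxy-6-methyl-2-methylidene-8-(PMB-oxy)-7-[3-(TBDPS-oxy)prop-1-en-2-yl]-4-(TES-oxy)octanoate (both C3 epimers)
Product: 21 methyl (2Z,4S,6S,7R)-2-(bromomethyl)-6-ethenyl-6-methyl-8-(PMB-oxy)-7-[3-(TBDPS-oxy)prop-1-en-2-yl]-4-(TES-oxy)oct-2-enoate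
Conditions: NBS, Me2S, CH2Cl2, 0 °C → rt
Reagents that add atoms: N-bromosuccinimide, O=C1CCC(=O)N1Br
Why: Bromination of a Baylis–Hillman alcohol with allylic transposition (Corey–Kim-type alkoxysulfonium salt attacked by bromide at C13 in the SN2′ sense). The trisubstituted enoate forms with the ester trans to C8, that is the (Z)-bromide, and both C7 epimers converge.

Step 15
Reactants: 21 methyl (2Z,4S,6S,7R)-2-(bromomethyl)-6-ethenyl-6-methyl-8-(PMB-oxy)-7-[3-(TBDPS-oxy)prop-1-en-2-yl]-4-(TES-oxy)oct-2-enoate
Product: 22 methyl (2Z,4S,6S,7R)-2-(bromomethyl)-6-ethenyl-8-hydroxy-6-methyl-7-[3-(TBDPS-oxy)prop-1-en-2-yl]-4-(TES-oxy)oct-2-enoate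
Conditions: DDQ, CH2Cl2/pH 7 buffer, 0 °C
Reagents that add atoms: none
Why: Oxidative cleavage of a PMB ether by DDQ (hydride abstraction from the electron-rich benzylic position, then hydrolysis); under buffered conditions the silyl ethers, the enoate and the allylic bromide are left alone.

Step 16
Reactants: 22 methyl (2Z,4S,6S,7R)-2-(bromomethyl)-6-ethenyl-8-hydroxy-6-methyl-7-[3-(TBDPS-oxy)prop-1-en-2-yl]-4-(TES-oxy)oct-2-enoate
Product: 23 methyl (2Z,4S,6S,7R)-2-(bromomethyl)-6-ethenyl-6-methyl-8-oxo-7-[3-(TBDPS-oxy)prop-1-en-2-yl]-4-(TES-oxy)oct-2-enoate (cyclisation precursor)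
Conditions: Dess–Martin periodinane, NaHCO3, CH2Cl2, 0 °C → rt; used at once
Reagents that add atoms: none
Why: Dess–Martin oxidation of a primary alcohol under buffered, non-basic conditions, so that the β,γ-unsaturated aldehyde keeps its C5 configuration.

Step 17
Reactants: 23 methyl (2Z,4S,6S,7R)-2-(bromomethyl)-6-ethenyl-6-methyl-8-oxo-7-[3-(TBDPS-oxy)prop-1-en-2-yl]-4-(TES-oxy)oct-2-enoate (cyclisation precursor)
Product: 25 methyl 2-[(1S,2R,3R,4S,6S)-4-ethenyl-2-hydroxy-4-methyl-3-[3-(TBDPS-oxy)prop-1-en-2-yl]-6-(TES-oxy)cyclohexyl]prop-2-enoate, via allylchromium dichloride 24 (not isolated)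
Conditions: CrCl2 (5 equiv), THF (0.01 M), rt; aq. NH4Cl
Reagents that add atoms: none
Why: Two one-electron transfers from CrCl2 (divalent chromium) replace the C13–Br bond by a C13–Cr bond of trivalent chromium (24), an allyl metal that is nucleophilic at its γ-carbon C7; chromium binds the C6 carbonyl oxygen and C7 adds to C6 through a six-membered chair (Cr, O, C6, C7, C11, C13) while the double bond moves to C11=C13. The closest known reaction type is the intramolecular Nozaki–Hiyama (chromium Barbier) allylation of aldehydes by 2-(bromomethyl)alk-2-enoates, an established entry to carbocycle-fused hydroxy acrylates and α-methylene-γ-butyrolactones. The carbocycle C5–C10 closes in the 6-exo-trig mode (the C6=O bond and the C7=C11 bond both lie outside the new ring). The σ-allylchromium should interconvert between its geometrical isomers through the C7-bound form, so the (Z)-geometry of the bromide is not transmitted; the (E)-isomer reacts through a trans-fused chair–chair array in which the forming ring carries the C5 arm, the C8 silyloxy group and the C10 vinyl group equatorial and the C10 methyl axial. C7 is thereby controlled by C8 and C10 (the C7–C11 bond becomes equatorial, β), and C6 by C5 and by the trans fusion of the chromium chair (C6–O equatorial, α). The selectivity required is the anti, trans-diequatorial relation at C6/C7 in the correct sense to C5, C8 and C10: the syn alternative from the (Z)-allylchromium would place the C6–O–Cr bond axial and 1,3-diaxial to the C10 methyl, and the inverted chair would place the C8 silyloxy and C10 vinyl groups 1,3-diaxial. CrCl2 leaves the ester, the silyl ethers and the isolated alkenes untouched, the neutral medium preserves the labile C5 centre, the addition is irreversible, and high dilution suppresses intermolecular coupling.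

Step 18
Reactants: 25 methyl 2-[(1S,2R,3R,4S,6S)-4-ethenyl-2-hydroxy-4-methyl-3-[3-(TBDPS-oxy)prop-1-en-2-yl]-6-(TES-oxy)cyclohexyl]prop-2-enoate
Product: 26 (3aS,4S,6S,7R,7aR)-6-ethenyl-6-methyl-3-methylidene-7-[3-(TBDPS-oxy)prop-1-en-2-yl]-4-(TES-oxy)hexahydro-1-benzofuran-2(3H)-one
Conditions: CSA (cat.), 5 Å molecular sieves, CH2Cl2, rt
Reagents that add atoms: none
Why: Acid-catalysed intramolecular transesterification (lactonisation) of the trans-diequatorial γ-hydroxy ester; only O6 is free, so the 6,12-lactone is the sole possible ring. Anhydrous catalytic acid with sieves to take up methanol is chosen to spare the C8 silyl ether.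

Step 19
Reactants: 26 (3aS,4S,6S,7R,7aR)-6-ethenyl-6-methyl-3-methylidene-7-[3-(TBDPS-oxy)prop-1-en-2-yl]-4-(TES-oxy)hexahydro-1-benzofuran-2(3H)-one
Product: 27 (3aR,4S,6S,7R,7aR)-6-ethenyl-4-hydroxy-6-methyl-3-methylidene-7-[3-(TBDPS-oxy)prop-1-en-2-yl]hexahydro-1-benzofuran-2(3H)-one
Conditions: HF·pyridine, pyridine, THF, 0 °C
Reagents that add atoms: none
Why: Selective desilylation: a secondary TES ether is cleaved by buffered HF·pyridine far faster than a primary TBDPS ether, and the non-basic medium avoids translactonisation and conjugate addition.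

Step 20
Reactants: 28 methyl (2R)-3-hydroxy-2-methylpropanoate (Roche ester)
Product: 29 methyl (2R)-2-methyl-3-(TBS-oxy)propanoate
Conditions: t-BuMe2SiCl, imidazole, CH2Cl2, 0 °C → rt
Reagents that add atoms: tert-butyl(chloro)dimethylsilane, CC(C)(C)[Si](C)(C)Cl
Why: Silyl ether formation at the primary alcohol, so that the acid cannot acylate itself in step 22.

Step 21
Reactants: 29 methyl (2R)-2-methyl-3-(TBS-oxy)propanoate
Product: 30 (2R)-2-methyl-3-(TBS-oxy)propanoic acid
Conditions: LiOH, THF/H2O, 0 °C; then aq. HCl to pH 4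
Reagents that add atoms: lithium hydroxide, [Li+].[OH-]
Why: Saponification of a methyl ester at 0 °C; under these conditions hydroxide should not epimerise the α-centre of a simple alkanoate, and the primary silyl ether survives.

Step 22
Reactants: 27 (3aR,4S,6S,7R,7aR)-6-ethenyl-4-hydroxy-6-methyl-3-methylidene-7-[3-(TBDPS-oxy)prop-1-en-2-yl]hexahydro-1-benzofuran-2(3H)-one; 30 (2R)-2-methyl-3-(TBS-oxy)propanoic acid
Product: 32 (3aR,4S,6S,7R,7aR)-6-ethenyl-6-methyl-3-methylidene-2-oxo-7-[3-(TBDPS-oxy)prop-1-en-2-yl]octahydro-1-benzofuran-4-yl (2R)-2-methyl-3-(TBS-oxy)propanoate, via mixed anhydride 31 (not isolated)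
Conditions: 30, 2,4,6-Cl3C6H2COCl, Et3N, toluene, rt; then 27, DMAP, 0 °C → rt
Reagents that add atoms: none
Why: Yamaguchi esterification (mixed anhydride, acyl transfer by DMAP) of the equatorial C8 alcohol with retention at C8. Low temperature and short exposure to base limit translactonisation toward O8 and ketene-mediated epimerisation of the acyl α-centre.

Step 23
Reactants: 32 (3aR,4S,6S,7R,7aR)-6-ethenyl-6-methyl-3-methylidene-2-oxo-7-[3-(TBDPS-oxy)prop-1-en-2-yl]octahydro-1-benzofuran-4-yl (2R)-2-methyl-3-(TBS-oxy)propanoate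
Product: 33 (3aR,4S,6S,7R,7aR)-6-ethenyl-7-(3-hydroxyprop-1-en-2-yl)-6-methyl-3-methylidene-2-oxooctahydro-1-benzofuran-4-yl (2R)-3-hydroxy-2-methylpropanoate (target)
Conditions: HF·pyridine, pyridine, THF, 0 °C → rt
Reagents that add atoms: none
Why: Fluoride-mediated cleavage of both primary silyl ethers with buffered HF·pyridine, which is neither basic nor nucleophilic enough to attack the α-methylene lactone, the C8 ester or its α-centre.

## Compound list

1 | bromoallyl alcohol (2-bromoprop-2-en-1-ol) | OCC(Br)=C | starting material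
2 | [(2-bromoprop-2-en-1-yl)oxy](tert-butyl)diphenylsilane | C=C(Br)CO[Si](c1ccccc1)(c1ccccc1)C(C)(C)C | intermediate
3 | alkenyllithium, 2-lithio-3-(TBDPS-oxy)prop-1-ene (not isolated) | [Li]C(=C)CO[Si](c1ccccc1)(c1ccccc1)C(C)(C)C | intermediate
4 | pinacol [3-(TBDPS-oxy)prop-1-en-2-yl]boronate | C=C(CO[Si](c1ccccc1)(c1ccccc1)C(C)(C)C)B1OC(C)(C)C(C)(C)O1 | intermediate
5 | furan-2(5H)-one | O=C1OCC=C1 | starting material
6 | (4R)-4-[3-(TBDPS-oxy)prop-1-en-2-yl]oxolan-2-one | O=C1C[C@H](C(=C)CO[Si](c2ccccc2)(c2ccccc2)C(C)(C)C)CO1 | intermediate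
7 | (S)-solketal, [(4S)-2,2-dimethyl-1,3-dioxolan-4-yl]methanol | OC[C@H]1COC(C)(C)O1 | starting material
8 | [(4R)-2,2-dimethyl-1,3-dioxolan-4-yl]methyl trifluoromethanesulfonate | O=S(=O)(OC[C@H]1COC(C)(C)O1)C(F)(F)F | intermediate
9 | lithium enolate of 6 (not isolated) | [Li]OC1=C[C@H](C(=C)CO[Si](c2ccccc2)(c2ccccc2)C(C)(C)C)CO1 | intermediate
10 | (3S,4R)-3-{[(4S)-2,2-dimethyl-1,3-dioxolan-4-yl]methyl}-4-[3-(TBDPS-oxy)prop-1-en-2-yl]oxolan-2-one (3,4-trans) | O=C1OC[C@@H](C(=C)CO[Si](c2ccccc2)(c2ccccc2)C(C)(C)C)[C@@H]1C[C@H]1COC(C)(C)O1 | intermediate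
11 | lithium enolate of 10 (not isolated) | [Li]OC1=C(C[C@H]2COC(C)(C)O2)[C@H](C(=C)CO[Si](c2ccccc2)(c2ccccc2)C(C)(C)C)CO1 | intermediate
12 | (3R,4S)-3-{[(4S)-2,2-dimethyl-1,3-dioxolan-4-yl]methyl}-3-methyl-4-[3-(TBDPS-oxy)prop-1-en-2-yl]oxolan-2-one (methyl trans to the alkenyl group) | C[C@@]1(C[C@H]2COC(C)(C)O2)[C@H](C(=C)CO[Si](c2ccccc2)(c2ccccc2)C(C)(C)C)COC1=O | intermediate
13 | (3R,4S)-lactol of 12 (oxolan-2-ol; anomer mixture) | C[C@@]1(C[C@H]2COC(C)(C)O2)[C@H](C(=C)CO[Si](c2ccccc2)(c2ccccc2)C(C)(C)C)COC1O | intermediate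
14 | (2R,3S)-3-{[(4S)-2,2-dimethyl-1,3-dioxolan-4-yl]methyl}-3-methyl-2-[3-(TBDPS-oxy)prop-1-en-2-yl]pent-4-en-1-ol | C=C[C@](C)(C[C@H]1COC(C)(C)O1)[C@@H](CO)C(=C)CO[Si](c1ccccc1)(c1ccccc1)C(C)(C)C | intermediate
15 | PMB ether of 14 | C=C[C@](C)(C[C@H]1COC(C)(C)O1)[C@@H](COCc1ccc(OC)cc1)C(=C)CO[Si](c1ccccc1)(c1ccccc1)C(C)(C)C | intermediate
16 | (2S,4S,5R)-4-ethenyl-4-methyl-6-(PMB-oxy)-5-[3-(TBDPS-oxy)prop-1-en-2-yl]hexane-1,2-diol | C=C[C@](C)(C[C@H](O)CO)[C@@H](COCc1ccc(OC)cc1)C(=C)CO[Si](c1ccccc1)(c1ccccc1)C(C)(C)C | intermediate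
17 | 1,2-bis(TES) ether of 16 | C=C[C@](C)(C[C@H](O[Si](CC)(CC)CC)CO[Si](CC)(CC)CC)[C@@H](COCc1ccc(OC)cc1)C(=C)CO[Si](c1ccccc1)(c1ccccc1)C(C)(C)C | intermediate
18 | (2S,4S,5R)-4-ethenyl-4-methyl-6-(PMB-oxy)-5-[3-(TBDPS-oxy)prop-1-en-2-yl]-2-(TES-oxy)hexanal | C=C[C@](C)(C[C@H](O[Si](CC)(CC)CC)C=O)[C@@H](COCc1ccc(OC)cc1)C(=C)CO[Si](c1ccccc1)(c1ccccc1)C(C)(C)C | intermediate
19 | methyl acrylate | C=CC(=O)OC | starting material
20 | methyl (4S,6S,7R)-6-ethenyl-3-hydroxy-6-methyl-2-methylidene-8-(PMB-oxy)-7-[3-(TBDPS-oxy)prop-1-en-2-yl]-4-(TES-oxy)octanoate (both C3 epimers) | C=C[C@](C)(C[C@H](O[Si](CC)(CC)CC)C(O)C(=C)C(=O)OC)[C@@H](COCc1ccc(OC)cc1)C(=C)CO[Si](c1ccccc1)(c1ccccc1)C(C)(C)C | intermediate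
21 | methyl (2Z,4S,6S,7R)-2-(bromomethyl)-6-ethenyl-6-methyl-8-(PMB-oxy)-7-[3-(TBDPS-oxy)prop-1-en-2-yl]-4-(TES-oxy)oct-2-enoate | C=C[C@](C)(C[C@H](O[Si](CC)(CC)CC)/C=C(\CBr)C(=O)OC)[C@@H](COCc1ccc(OC)cc1)C(=C)CO[Si](c1ccccc1)(c1ccccc1)C(C)(C)C | intermediate
22 | methyl (2Z,4S,6S,7R)-2-(bromomethyl)-6-ethenyl-8-hydroxy-6-methyl-7-[3-(TBDPS-oxy)prop-1-en-2-yl]-4-(TES-oxy)oct-2-enoate | C=C[C@](C)(C[C@H](O[Si](CC)(CC)CC)/C=C(\CBr)C(=O)OC)[C@@H](CO)C(=C)CO[Si](c1ccccc1)(c1ccccc1)C(C)(C)C | intermediate
23 | methyl (2Z,4S,6S,7R)-2-(bromomethyl)-6-ethenyl-6-methyl-8-oxo-7-[3-(TBDPS-oxy)prop-1-en-2-yl]-4-(TES-oxy)oct-2-enoate (cyclisation precursor) | C=C[C@](C)(C[C@H](O[Si](CC)(CC)CC)/C=C(\CBr)C(=O)OC)[C@@H](C=O)C(=C)CO[Si](c1ccccc1)(c1ccccc1)C(C)(C)C | intermediate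
24 | allylchromium dichloride from 23, (E)-form, trivalent chromium on C13 (not isolated) | C=C[C@](C)(C[C@H](O[Si](CC)(CC)CC)/C=C(/C[Cr](Cl)Cl)C(=O)OC)[C@@H](C=O)C(=C)CO[Si](c1ccccc1)(c1ccccc1)C(C)(C)C | intermediate
25 | methyl 2-[(1S,2R,3R,4S,6S)-4-ethenyl-2-hydroxy-4-methyl-3-[3-(TBDPS-oxy)prop-1-en-2-yl]-6-(TES-oxy)cyclohexyl]prop-2-enoate (6α-hydroxy, 7β-acrylate) | C=C[C@]1(C)C[C@H](O[Si](CC)(CC)CC)[C@@H](C(=C)C(=O)OC)[C@H](O)[C@H]1C(=C)CO[Si](c1ccccc1)(c1ccccc1)C(C)(C)C | intermediate
26 | (3aS,4S,6S,7R,7aR)-6-ethenyl-6-methyl-3-methylidene-7-[3-(TBDPS-oxy)prop-1-en-2-yl]-4-(TES-oxy)hexahydro-1-benzofuran-2(3H)-one | C=C[C@]1(C)C[C@H](O[Si](CC)(CC)CC)[C@H]2C(=C)C(=O)O[C@@H]2[C@H]1C(=C)CO[Si](c1ccccc1)(c1ccccc1)C(C)(C)C | intermediate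
27 | (3aR,4S,6S,7R,7aR)-6-ethenyl-4-hydroxy-6-methyl-3-methylidene-7-[3-(TBDPS-oxy)prop-1-en-2-yl]hexahydro-1-benzofuran-2(3H)-one | C=C[C@]1(C)C[C@H](O)[C@H]2C(=C)C(=O)O[C@@H]2[C@H]1C(=C)CO[Si](c1ccccc1)(c1ccccc1)C(C)(C)C | intermediate
28 | methyl (2R)-3-hydroxy-2-methylpropanoate (Roche ester) | COC(=O)[C@H](C)CO | starting material
29 | methyl (2R)-2-methyl-3-(TBS-oxy)propanoate | COC(=O)[C@H](C)CO[Si](C)(C)C(C)(C)C | intermediate
30 | (2R)-2-methyl-3-(TBS-oxy)propanoic acid | OC(=O)[C@H](C)CO[Si](C)(C)C(C)(C)C | intermediate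
31 | mixed anhydride of 30 with 2,4,6-trichlorobenzoic acid (not isolated) | O=C(OC(=O)[C@H](C)CO[Si](C)(C)C(C)(C)C)c1c(Cl)cc(Cl)cc1Cl | intermediate
32 | (3aR,4S,6S,7R,7aR)-6-ethenyl-6-methyl-3-methylidene-2-oxo-7-[3-(TBDPS-oxy)prop-1-en-2-yl]octahydro-1-benzofuran-4-yl (2R)-2-methyl-3-(TBS-oxy)propanoate | C=C[C@]1(C)C[C@H](OC(=O)[C@H](C)CO[Si](C)(C)C(C)(C)C)[C@H]2C(=C)C(=O)O[C@@H]2[C@H]1C(=C)CO[Si](c1ccccc1)(c1ccccc1)C(C)(C)C | intermediate
33 | (3aR,4S,6S,7R,7aR)-6-ethenyl-7-(3-hydroxyprop-1-en-2-yl)-6-methyl-3-methylidene-2-oxooctahydro-1-benzofuran-4-yl (2R)-3-hydroxy-2-methylpropanoate | C=C[C@]1(C)C[C@H](OC(=O)[C@H](C)CO)[C@H]2C(=C)C(=O)O[C@@H]2[C@H]1C(=C)CO | target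

## Step count and least certain steps

Total step count: 23. Longest linear sequence: 20 steps (steps 1–3, 5–19, 22 and 23); steps 4, 20 and 21 prepare the two side branches.

Step 17 (key step). The most likely failure is closure through the cis-fused chair before the allylchromium has equilibrated to its (E)-form, which erodes the anti relation at C6/C7. Protonation or dimerisation of the allylchromium is possible if dilution is insufficient. The fallback sets out from 23 and rejoins the route at 26. The syn adduct, methyl 2-[(1S,2S,3R,4S,6S)-4-ethenyl-2-hydroxy-4-methyl-3-[3-(TBDPS-oxy)prop-1-en-2-yl]-6-(TES-oxy)cyclohexyl]prop-2-enoate F1 (6β-hydroxy), is not discarded. Its methyl ester is hydrolysed with Me3SnOH in 1,2-dichloroethane to the hydroxy acid F2. F2 is closed under Mitsunobu conditions (PPh3, diisopropyl azodicarboxylate, toluene, 0 °C), in which the carboxylate displaces the activated axial C6 oxygen with inversion and gives the trans-fused lactone 26.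

Step 3. Transmetalation of the α-branched alkenylboronate may be slow, so that protodeboronation and ring opening of the butenolide in the aqueous medium compete, and the facial selectivity may be incomplete. The fallback sets out from 3 and 5 and rejoins the route at 10. Two equivalents of 3 and CuBr·SMe2 give the lithium dialkenylcuprate F3, which adds to 5 at −78 °C without any chiral ligand. 6 is then formed together with its enantiomer, (4S)-4-[3-(TBDPS-oxy)prop-1-en-2-yl]oxolan-2-one F4. Alkylation of the mixture with 8 as in step 5 turns the pair into 10 and its diastereomer, (3R,4S)-3-{[(4S)-2,2-dimethyl-1,3-dioxolan-4-yl]methyl}-4-[3-(TBDPS-oxy)prop-1-en-2-yl]oxolan-2-one F5. The dioxolane centre from the chiral pool thus acts as the resolving element, and 10 is separated by chromatography.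

Step 13. The amine-catalysed addition may be slow, and over days the amine could epimerise the α-silyloxy aldehyde at C8. The fallback sets out from 18 and rejoins the route at 20. Methyl propiolate is hydroaluminated with iBu2AlH in THF in the presence of N-methylmorpholine N-oxide to the α-aluminoacrylate, methyl 2-(diisobutylalumanyl)prop-2-enoate F6. F6 adds to 18 within hours at low temperature and gives 20 without an amine base.

Step 18. The C8 triethylsilyl group may be lost under the acid before ring closure is complete, after which O8 competes with O6 for the ester; closure of the trans-fused ring may also be sluggish. The fallback sets out from 25 and rejoins the route at 26. The methyl ester is hydrolysed with Me3SnOH to the hydroxy acid, 2-[(1S,2R,3R,4S,6S)-4-ethenyl-2-hydroxy-4-methyl-3-[3-(TBDPS-oxy)prop-1-en-2-yl]-6-(TES-oxy)cyclohexyl]prop-2-enoic acid F7. F7 is lactonised by carboxyl activation (EDC, DMAP cat., CH2Cl2, 0 °C), so that no acid and no free alkoxide meet the silyl ether.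

Step 22. Under the basic acylation medium the free 8-hydroxy lactone may translactonise toward O8, and the activated acid may epimerise through a ketene. The fallback sets out from 27 and 30 and rejoins the route at 32. 30 is converted with DCC (0.5 equiv) into its symmetrical anhydride, (2R)-2-methyl-3-(TBS-oxy)propanoic anhydride F8. The acyl group is transferred to 27 under Lewis acid catalysis (Bi(OTf)3 or Sc(OTf)3, MeCN, −20 °C), which involves neither an amine base nor an acylpyridinium ion.

## Further compounds

F1 | step 17 | methyl 2-[(1S,2S,3R,4S,6S)-4-ethenyl-2-hydroxy-4-methyl-3-[3-(TBDPS-oxy)prop-1-en-2-yl]-6-(TES-oxy)cyclohexyl]prop-2-enoate (C6 epimer of 25) | C=C[C@]1(C)C[C@H](O[Si](CC)(CC)CC)[C@@H](C(=C)C(=O)OC)[C@@H](O)[C@H]1C(=C)CO[Si](c1ccccc1)(c1ccccc1)C(C)(C)C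
F2 | step 17 | 2-[(1S,2S,3R,4S,6S)-4-ethenyl-2-hydroxy-4-methyl-3-[3-(TBDPS-oxy)prop-1-en-2-yl]-6-(TES-oxy)cyclohexyl]prop-2-enoic acid | C=C[C@]1(C)C[C@H](O[Si](CC)(CC)CC)[C@@H](C(=C)C(=O)O)[C@@H](O)[C@H]1C(=C)CO[Si](c1ccccc1)(c1ccccc1)C(C)(C)C
F3 | step 3 | lithium bis[3-(TBDPS-oxy)prop-1-en-2-yl]cuprate | [Li+].C=C(CO[Si](c1ccccc1)(c1ccccc1)C(C)(C)C)[Cu-]C(=C)CO[Si](c1ccccc1)(c1ccccc1)C(C)(C)C
F4 | step 3 | (4S)-4-[3-(TBDPS-oxy)prop-1-en-2-yl]oxolan-2-one (enantiomer of 6) | O=C1C[C@@H](C(=C)CO[Si](c2ccccc2)(c2ccccc2)C(C)(C)C)CO1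
F5 | step 3 | (3R,4S)-3-{[(4S)-2,2-dimethyl-1,3-dioxolan-4-yl]methyl}-4-[3-(TBDPS-oxy)prop-1-en-2-yl]oxolan-2-one (diastereomer of 10) | O=C1OC[C@H](C(=C)CO[Si](c2ccccc2)(c2ccccc2)C(C)(C)C)[C@H]1C[C@H]1COC(C)(C)O1
F6 | step 13 | methyl 2-(diisobutylalumanyl)prop-2-enoate | C=C([Al](CC(C)C)CC(C)C)C(=O)OC
F7 | step 18 | 2-[(1S,2R,3R,4S,6S)-4-ethenyl-2-hydroxy-4-methyl-3-[3-(TBDPS-oxy)prop-1-en-2-yl]-6-(TES-oxy)cyclohexyl]prop-2-enoic acid | C=C[C@]1(C)C[C@H](O[Si](CC)(CC)CC)[C@@H](C(=C)C(=O)O)[C@H](O)[C@H]1C(=C)CO[Si](c1ccccc1)(c1ccccc1)C(C)(C)C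
F8 | step 22 | (2R)-2-methyl-3-(TBS-oxy)propanoic anhydride | C[C@H](CO[Si](C)(C)C(C)(C)C)C(=O)OC(=O)[C@H](C)CO[Si](C)(C)C(C)(C)C
A1 | alternative 1 | (6S)-6-(2,2-dimethoxyethyl)-1-hydroxy-7-methylocta-1,7-dien-3-one (hydroxymethylene ketone) | OC=CC(=O)CC[C@@H](CC(OC)OC)C(C)=C
A2 | alternative 1 | 4-(2,2-dimethoxyethyl)-3-methyl-3-(2-oxoethyl)cyclohexanone, methyl cis to the acetal arm | O=CC[C@]1(C)CC(=O)CC[C@H]1CC(OC)OC
A3 | alternative 2 | 7β-ethynyl-6α-hydroxy cyclohexane with 8α-triethylsilyloxy and 15-(tert-butyldimethylsilyl)oxy groups | C=C[C@]1(C)C[C@H](O[Si](CC)(CC)CC)[C@@H](C#C)[C@H](O)[C@H]1C(=C)CO[Si](C)(C)C(C)(C)C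
A4 | alternative 2 | bis-silyl ether of the 8α,15-dihydroxy α-methylene lactone | C=C[C@]1(C)C[C@H](O[Si](CC)(CC)CC)[C@H]2C(=C)C(=O)O[C@@H]2[C@H]1C(=C)CO[Si](C)(C)C(C)(C)C
A5 | alternative 3 | acyclic (E)-allylsilane with C6 aldehyde, C7 acetate arm, C8 tert-butyldimethylsilyl ether and C15 TBDPS ether | C=C[C@](C)(C[C@H](O[Si](C)(C)C(C)(C)C)[C@@H](CC(=O)OC)C=O)/C=C(/C[Si](C)(C)C)CO[Si](c1ccccc1)(c1ccccc1)C(C)(C)C
A6 | alternative 3 | 6-hydroxy cyclohexane with C5 silyloxypropenyl and C7 acetate arm | C=C[C@]1(C)C[C@H](O[Si](C)(C)C(C)(C)C)[C@@H](CC(=O)OC)[C@H](O)[C@H]1C(=C)CO[Si](c1ccccc1)(c1ccccc1)C(C)(C)C
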